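**Assumption:** the target has no stereocentre and no configurationally stable axis, so it is achiral and the given SMILES is its full stereochemical description; no enantiocontrol is needed.

**Retrosynthetic overview**
1. Target 7 ⇒ diketone 6: open the pyranone at the aryl C–O bond O1–C8a; this bond is made last by a dehydrogenative C–H/O–H cyclisation, and the pyranone is the only ring formed in the route.
2. Diketone 6 ⇒ methyl ketone 4 + ester 5: crossed Claisen condensation (C3–C4 bond of the flavone).
3. Ketone 4 ⇒ 1,2,4-trimethoxybenzene 1 + Weinreb amide 2: lithiation at C3 (aryllithium 3), then acetylation.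
4. Both benzene rings are bought with all five methoxy groups in place; no protecting groups are used.

**Step 1**
Reactants: 1 1,2,4-trimethoxybenzene; 2 N-methoxy-N-methylacetamide
Product: 4 1-(2,3,6-trimethoxyphenyl)ethan-1-one, via 2,3,6-trimethoxyphenyllithium 3 (not isolated)
Conditions: n-BuLi (1.1 equiv), THF, 0 °C → rt; then 2, −78 °C → rt; aq. HCl
Reagents that add atoms: none
Why: Directed ortho-lithiation takes place at C3, the position flanked by two methoxy groups, and the Weinreb ketone synthesis stops cleanly at the methyl ketone.

**Step 2**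
Reactants: 4 1-(2,3,6-trimethoxyphenyl)ethan-1-one; 5 methyl 2,3-dimethoxybenzoate
Product: 6 1-(2,3-dimethoxyphenyl)-3-(2,3,6-trimethoxyphenyl)propane-1,3-dione
Conditions: NaH (2.5 equiv), THF, reflux; then aq. HCl
Reagents that add atoms: none
Why: Crossed Claisen condensation of a methyl ketone with a non-enolisable aryl ester, driven by irreversible deprotonation of the β-diketone formed; the di-ortho-substituted ketone 4 does not self-condense.

**Step 3**
Reactants: 6 1-(2,3-dimethoxyphenyl)-3-(2,3,6-trimethoxyphenyl)propane-1,3-dione
Product: 7 5,6,2',3',6'-pentamethoxyflavone [5,6-dimethoxy-2-(2,3,6-trimethoxyphenyl)-4H-chromen-4-one]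
Conditions: Pd(OAc)2 (10 mol %), IPr (12 mol %), 4,5-diazafluoren-9-one (10 mol %), MesCO2Na (50 mol %), air (1 atm), mesitylene, 120 °C
Reagents that add atoms: none
Why: Proposed new method: a Pd(II)-catalysed aerobic dehydrogenative C–H/O–H cyclisation of a 1,3-diaryl-1,3-diketone (a "vinylogous C–H lactonisation"), in which the enolate oxygen on the trimethoxyphenyl-bearing carbon binds Pd(II), carboxylate-assisted concerted metalation–deprotonation cleaves the only ortho C–H in the molecule (C6–H of the 2,3-dimethoxyphenyl ring; the other ring has both ortho positions blocked by OMe, so the regiochemistry is unambiguous) to give a seven-membered oxapalladacycle, C(aryl)–O reductive elimination (helped by the bulky NHC and by formation of the γ-pyranone) makes O1–C8a, and air with diazafluorenone returns Pd(0) to Pd(II); the closest known reaction types are the Pd-catalysed aerobic phenol-directed C–H activation/C–O cyclisation of 2-arylphenols to dibenzofurans and the dehydrogenative lactonisation of 2-arylbenzoic acids, while aryl–O(enolate) reductive elimination is known from intramolecular enolate O-arylation of 2-haloaryl ketones.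

**Compound list**
1 | 1,2,4-trimethoxybenzene | COc1ccc(OC)c(OC)c1 | starting material
2 | N-methoxy-N-methylacetamide | CC(=O)N(C)OC | starting material
3 | 2,3,6-trimethoxyphenyllithium | [Li]c1c(OC)ccc(OC)c1OC | intermediate
4 | 1-(2,3,6-trimethoxyphenyl)ethan-1-one | CC(=O)c1c(OC)ccc(OC)c1OC | intermediate
5 | methyl 2,3-dimethoxybenzoate | COC(=O)c1cccc(OC)c1OC | starting material
6 | 1-(2,3-dimethoxyphenyl)-3-(2,3,6-trimethoxyphenyl)propane-1,3-dione (largely the chelated enol) | COc1cccc(C(=O)CC(=O)c2c(OC)ccc(OC)c2OC)c1OC | intermediate
7 | 5,6,2',3',6'-pentamethoxyflavone | COc1ccc(OC)c(-c2cc(=O)c3c(OC)c(OC)ccc3o2)c1OC | target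

**Total step count:** 3
**Longest linear sequence:** 3 (1 → 4 → 6 → 7)

**Steps most likely to fail**

**Step 3 (the proposed new cyclisation), highest risk.** The diketonate may hold Pd(II) as an unreactive O,O-chelate. C–O reductive elimination from Pd(II) may be slow. Air was chosen as oxidant because iodine(III) or persulfate oxidants would attack the enolisable CH2 and the 3',6'-dimethoxy (hydroquinone dimethyl ether) ring. The fallback uses known chemistry and makes the same O1–C8a bond by intramolecular copper-catalysed O-arylation of an aryl bromide. It sets out from ester 5 and ketone 4, bypasses 6 and comes back at target 7. Ester 5 is saponified in aqueous NaOH to sodium 2,3-dimethoxybenzoate F4, which is not isolated. It is brominated in the same pot with 1,3-dibromo-5,5-dimethylhydantoin, para to the 3-methoxy group, and acidified to give 6-bromo-2,3-dimethoxybenzoic acid F5. SOCl2 (cat. DMF, toluene, 70 °C) converts this into 6-bromo-2,3-dimethoxybenzoyl chloride F6. F6 C-acylates ketone 4 under soft enolisation (MgBr2·OEt2, i-Pr2NEt, CH2Cl2, rt) to give 1-(6-bromo-2,3-dimethoxyphenyl)-3-(2,3,6-trimethoxyphenyl)propane-1,3-dione F7. Ullmann-type ring closure (CuI 10 mol %, 1,10-phenanthroline 20 mol %, K2CO3, DMF, 110 °C) then gives 7.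

**Step 1.** The hindered aryllithium 3 may deprotonate the acetamide instead of adding to it, returning 1. The fallback sets out from 1 and comes back at 4. Compound 1 is lithiated as before and aryllithium 3 is trapped with acetaldehyde at −78 °C to give racemic 1-(2,3,6-trimethoxyphenyl)ethan-1-ol F1. Dess–Martin periodinane (CH2Cl2, rt) then oxidises this benzylic alcohol to ketone 4.

**Step 2.** The Claisen condensation may stall or reverse. The fallback replaces the reversible ester condensation by an irreversible acid-chloride C-acylation. It sets out from 5 and 4 and comes back at 6. Ester 5 is saponified (LiOH, THF/H2O, then HCl) to 2,3-dimethoxybenzoic acid F2. SOCl2 (cat. DMF, toluene, 70 °C) gives 2,3-dimethoxybenzoyl chloride F3. F3 acylates ketone 4 at carbon under soft enolisation (MgBr2·OEt2, i-Pr2NEt, CH2Cl2, rt) to give diketone 6.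

**Further compounds**
F1 | step 1 | 1-(2,3,6-trimethoxyphenyl)ethan-1-ol (racemic) | CC(O)c1c(OC)ccc(OC)c1OC
F2 | step 2 | 2,3-dimethoxybenzoic acid | COc1cccc(C(=O)O)c1OC
F3 | step 2 | 2,3-dimethoxybenzoyl chloride | COc1cccc(C(=O)Cl)c1OC
F4 | step 3 | sodium 2,3-dimethoxybenzoate | [Na+].[O-]C(=O)c1cccc(OC)c1OC
F5 | step 3 | 6-bromo-2,3-dimethoxybenzoic acid | COc1ccc(Br)c(C(=O)O)c1OC
F6 | step 3 | 6-bromo-2,3-dimethoxybenzoyl chloride | COc1ccc(Br)c(C(=O)Cl)c1OC
F7 | step 3 | 1-(6-bromo-2,3-dimethoxyphenyl)-3-(2,3,6-trimethoxyphenyl)propane-1,3-dione | COc1ccc(Br)c(C(=O)CC(=O)c2c(OC)ccc(OC)c2OC)c1OC
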